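The earlier runs and the new flask are simulated for substances that don't exist, noise included.

Stretching a straight line through the early target readings out to 12 h is a trap: that line assumes a steady rate, while target forms from substrate and partner.

the same everywhere: substrate 0.17 M; partner 0.162 M; free catalyst 14 mM
- Monday's: the very flask that is asked about, followed so far
- flask: time 12 h

- Monday's (time / h: idle adduct / %, target / %): 0.667: 0, 0.3; 1.33: 0.5, 3.1; 2.00: 2.8, 3.7; 2.50: 4.9, 4.9; 3.00: 4.5, 7.7; 4.00: 6.7, 9.0

(each reading ± 1 percentage point)

- a species is counted by the substrate in it: one idle adduct counts as two
- amounts and yields of target count idle adduct too
- the analysis behind the earlier runs scatters by 1 percentage point, standard deviation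
- in an amount of target, one idle adduct counts as one target

- how much idle adduct the flask holds at 12 h, in percent of the substrate charged
- how much target the flask holds at 12 h, in percent of the substrate charged
- how much substrate the flask holds at 12 h, in percent of the substrate charged

Two extreme versions of this flask can be solved in the head. In the zero-order one, the catalyst runs at a constant speed, so the 9.0 % of target at 4.00 h grows in proportion to time and reaches 27.0 %. In the second-order one, the rate follows c(substrate)·c(partner), with each target taking one of each. The two charges differ by 4.71 %, so they are treated as equal. The ratio of target made to substrate unconverted then grows in step with time, and its growth per hour is the turnover constant κ 0.0247 h⁻¹, read from one target reading that scatters by 1 percentage point. Over 12 h this gives target of 22.9 %. If the rate falls, but no faster than that product, the estimate of target in this flask lies between 22.9 % and 27.0 %, and this reckoning, itself subject to that scatter, commits to that range.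

The forecast gives idle adduct 15 %, target 22 % and substrate 70.5 %. Its target stands just below this range. Its ground: “This fits a rate proportional to substrate times partner, with no clear inhibition”.

The simulation gives idle adduct 11.8 %, target 23.8 % and substrate 51.7 %.

    partner + free catalyst → catalyst intermediate A (k = 0.302 M⁻¹ min⁻¹)
    catalyst intermediate A ⇌ catalyst intermediate B (K = 1.67, k = 3.27 min⁻¹)
    substrate + catalyst intermediate B → catalyst intermediate C (k = 0.152 M⁻¹ min⁻¹)
    catalyst intermediate C → free catalyst + target (k = 0.0332 min⁻¹)
    substrate + target ⇌ idle adduct, settled at all times (K = 3.73 M⁻¹)
    substrate + target → side product (k = 0.0111 M⁻¹ min⁻¹)
    substrate + free catalyst ⇌ idle complex, settled at all times (K = 9.19 M⁻¹)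

The substrate in this flask stands 19 points below the forecast, and the flask holds side product at 16.3 %, each one counted as two substrate. The target in this flask falls inside the range, 0.90 points above the end set by κ of 0.0247 h⁻¹.

For the neighbour flask with 0.035 M of free catalyst, κ and the slope are taken as proportional to the catalyst and so scaled by the ratio of 2.50. That gives a target range from 42.6 % to 67.5 %. The computed target there is 47.6 %.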